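**Retrosynthetic overview**
- The C5'–C6' bond is cut last: allylic bromide 24 (chromene half) is joined to the alkenylzirconocene from silyl ether 25 under Pd catalysis, then both silyl groups are removed.
- The chromene core 21 comes from one oxygen-tethered Dötz benzannulation of alkoxycarbene 19. Ring B (pyran) closes first by alkyne insertion (C8a–C4a); ring A (arene) closes second by CO uptake and 6π electrocyclisation (C5–C6, C6–C7).
- The strategy rests on ring A being a 1,4-dioxygenated benzene: ether oxygen O1 on C8a sits para to the free C6 hydroxyl, with a methyl on C8. This is the para-alkoxyphenol that an alkenyl(alkoxy)carbene, an alkyne and CO give, and O1 is the carbinol oxygen of C2, so the C2–O1 bond is carried intact from the start.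
- Carbene 19 comes from enynol 11 and acylchromate 16 (from 2-bromopropene and Cr(CO)6). Both S carbinol centres (C2 and C8') come from one building block, (S)-3,7-dimethyloct-6-en-1-yn-3-ol 4, made from geraniol.

Key step: step 11

Remark: a neutral tertiary alcohol is assumed to add too slowly to a thermally fragile acyloxycarbene, so 11 is delivered to chromium as its lithium alkoxide; the C8 hydroxyl is introduced after the alkynol is made so that 4 serves both halves.

**Step 1**
Reactants: 1 geraniol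
Product: 2 (2S,3S)-2,3-epoxygeraniol, [(2S,3S)-3-methyl-3-(4-methylpent-3-en-1-yl)oxiran-2-yl]methanol
Conditions: Ti(OiPr)4 (5 mol%), L-(+)-diethyl tartrate (7 mol%), t-BuOOH, 4 Å MS, CH2Cl2, −20 °C
Reagents that add atoms: tert-butyl hydroperoxide, CC(C)(C)OO
Why: Sharpless asymmetric epoxidation touches only the allylic 2,3-alkene, and the titanium–L-(+)-tartrate catalyst delivers oxygen to the face that gives the (2S,3S)-epoxide, which fixes the tertiary carbon that becomes C2 and C8' of the target.

**Step 2**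
Reactants: 2 (2S,3S)-2,3-epoxygeraniol
Product: 3 (2R,3S)-1-chloro-2,3-epoxy-3,7-dimethyloct-6-ene (chain numbering; same spatial arrangement as 2)
Conditions: PPh3, CCl4, NaHCO3, reflux
Reagents that add atoms: carbon tetrachloride, ClC(Cl)(Cl)Cl
Why: the Appel chlorination is an SN2 displacement at the primary carbon, so the epoxide and both of its stereocentres are left untouched.

**Step 3**
Reactants: 3 (2R,3S)-1-chloro-2,3-epoxy-3,7-dimethyloct-6-ene
Product: 4 (S)-3,7-dimethyloct-6-en-1-yn-3-ol
Conditions: LiN(iPr)2 (3.2 equiv), THF, −40 °C → rt; then H2O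
Reagents that add atoms: none
Why: base-induced fragmentation of a 2,3-epoxy chloride (deprotonation at C1, β-elimination that opens the epoxide, then dehydrochlorination to the alkyne) never breaks the C3–O bond, so the tertiary carbinol keeps its configuration and is S.

**Step 4**
Reactants: 4 (S)-3,7-dimethyloct-6-en-1-yn-3-ol
Product: 5 (2E,6S)-2,6-dimethyloct-2-en-7-yne-1,6-diol
Conditions: SeO2 (cat.), t-BuOOH, salicylic acid (cat.), CH2Cl2, rt
Reagents that add atoms: tert-butyl hydroperoxide, CC(C)(C)OO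
Why: catalytic SeO2 allylic hydroxylation (ene reaction, then [2,3]-sigmatropic shift) should attack the E-methyl group of the trisubstituted alkene, while the alkyne has no propargylic C–H and the tertiary alcohol is inert.

**Step 5**
Reactants: 5 (2E,6S)-2,6-dimethyloct-2-en-7-yne-1,6-diol
Product: 6 (3S,6E)-8-[(tert-butyldimethylsilyl)oxy]-3,7-dimethyloct-6-en-1-yn-3-ol
Conditions: TBSCl (1.05 equiv), imidazole, CH2Cl2, 0 °C
Reagents that add atoms: tert-butyldimethylsilyl chloride, CC(C)(C)[Si](C)(C)Cl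
Why: silylation of the primary allylic hydroxyl is far faster than that of the tertiary propargylic one, which stays free for the carbene.

**Step 6**
Reactants: 6 (3S,6E)-8-[(tert-butyldimethylsilyl)oxy]-3,7-dimethyloct-6-en-1-yn-3-ol
Product: 7 (3S,6E)-8-[(tert-butyldimethylsilyl)oxy]-1-iodo-3,7-dimethyloct-6-en-1-yn-3-ol
Conditions: N-iodosuccinimide (1.05 equiv), AgNO3 (10 mol%), acetone, 0 °C, dark
Reagents that add atoms: N-iodosuccinimide, O=C1CCC(=O)N1I
Why: electrophilic iodination of the terminal alkyne through its silver acetylide is fast at 0 °C, so iodoetherification of the distant alkene by the tertiary hydroxyl should not compete.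

**Step 7**
Reactants: 7 (3S,6E)-8-[(tert-butyldimethylsilyl)oxy]-1-iodo-3,7-dimethyloct-6-en-1-yn-3-ol
Product: 8 (1Z,3S,6E)-8-[(tert-butyldimethylsilyl)oxy]-1-iodo-3,7-dimethylocta-1,6-dien-3-ol
Conditions: 2-nitrobenzenesulfonylhydrazide, Et3N, THF/i-PrOH, rt
Reagents that add atoms: none
Why: diimide reduction transfers both hydrogens to one face of the iodoalkyne and so gives the Z-iodoalkene with the C–I bond intact, while the trisubstituted alkene is reduced much more slowly.

**Step 8**
Reactants: 8 (1Z,3S,6E)-8-[(tert-butyldimethylsilyl)oxy]-1-iodo-3,7-dimethylocta-1,6-dien-3-ol; 9 trimethylsilylacetylene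
Product: 11 (3Z,5S,8E)-10-[(tert-butyldimethylsilyl)oxy]-5,9-dimethyldeca-3,8-dien-1-yn-5-ol, via C-silylated enyne 10 (not isolated)
Conditions: Pd(PPh3)2Cl2 (3 mol%), CuI (6 mol%), Et3N, THF, rt; then K2CO3, MeOH, rt
Reagents that add atoms: none
Why: Sonogashira coupling retains the Z geometry of the alkenyl iodide, and methanolysis then removes only the C-silyl group because the alkyl silyl ether and the tertiary alcohol are stable to K2CO3 in methanol.

**Step 9**
Reactants: 12 2-bromopropene; 13 chromium hexacarbonyl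
Product: 16 tetramethylammonium pentacarbonyl(2-methylprop-2-enoyl)chromate, via isopropenyllithium 14 (not isolated), via lithium acylchromate 15 (not isolated)
Conditions: t-BuLi (2 equiv), Et2O, −78 °C; 13, Et2O, 0 °C → rt; then Me4NBr, H2O
Reagents that add atoms: tetramethylammonium bromide, C[N+](C)(C)C.[Br-]
Why: this is the first half of a Fischer carbene synthesis, in which bromine–lithium exchange and addition of the alkenyllithium to a CO ligand give the acylchromate, isolated as its stable tetramethylammonium salt by cation exchange.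

**Step 10**
Reactants: 16 tetramethylammonium pentacarbonyl(2-methylprop-2-enoyl)chromate; 11 (3Z,5S,8E)-10-[(tert-butyldimethylsilyl)oxy]-5,9-dimethyldeca-3,8-dien-1-yn-5-ol
Product: 19 pentacarbonyl[{[(3Z,5S,8E)-10-[(tert-butyldimethylsilyl)oxy]-5,9-dimethyldeca-3,8-dien-1-yn-5-yl]oxy}(prop-1-en-2-yl)methylidene]chromium, via pivaloyloxycarbene 17 (not isolated), via lithium alkoxide 18 (not isolated)
Conditions: 16 (2 equiv), t-BuCOCl (1.9 equiv), CH2Cl2, −40 °C; then 18 (from 11, n-BuLi 1.0 equiv, THF, −78 °C), −78 → −20 °C; cold filtration through silica under argon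
Reagents that add atoms: none
Why: alkoxy exchange through an acyloxycarbene (O-acylation of the acylchromate, then addition–elimination at the carbene carbon) is the route used for alkoxycarbenes of hindered alcohols; here the tertiary alcohol is used as its lithium alkoxide so that addition outruns decomposition of 17, the pivaloyl group steers attack to the carbene carbon, and the C–O bond of the stereocentre is not touched.

**Step 11**
Reactants: 19 pentacarbonyl[{[(3Z,5S,8E)-10-[(tert-butyldimethylsilyl)oxy]-5,9-dimethyldeca-3,8-dien-1-yn-5-yl]oxy}(prop-1-en-2-yl)methylidene]chromium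
Product: 21 (2S)-2-[(3E)-5-[(tert-butyldimethylsilyl)oxy]-4-methylpent-3-en-1-yl]-2,8-dimethyl-2H-chromen-6-ol, via tricarbonylchromium arene complex 20 (not isolated)
Conditions: THF (0.005 M), 55 °C, argon, dark; then MeCN, air, rt
Reagents that add atoms: none
Why: Proposed new method: heating expels one cis CO from 19, the tethered alkyne binds chromium and inserts into the Cr=C bond with its inner carbon bonding to the carbene carbon (C8a–C4a), which closes ring B, the pyran, as a six-membered ring by intramolecular carbene–alkyne insertion; the chromium vinylcarbene now centred on C5 takes up CO to a dienylketene (C5–C6), a 6π electrocyclisation onto the isopropenyl CH2 closes ring A (C6–C7), and enolisation gives the phenol as its Cr(CO)3 complex 20, which MeCN and air demetallate. The closest known reaction type is the intramolecular Dötz benzannulation of alkoxycarbenes that carry the alkyne on the carbene oxygen through a saturated chain; a tertiary allylic alkoxy group and a rigid Z-alkenyl tether lie outside what has been run. No stereocentre is created and the C2–O1 bond is never broken, so C2 keeps the S configuration fixed in step 1. The step needs alkyne insertion with the regiochemistry opposite to the intermolecular preference, and the three-atom Z-alkenyl tether secures it because only the inner alkyne carbon can reach the carbene carbon, the other mode requiring a meta-bridged arene; high dilution keeps intermolecular insertion out. It also needs phenol formation to win over cyclobutenone formation, which alkenyl carbenes in THF normally ensure, and an acid-free, weakly polar medium so that the tertiary allylic C–O bond does not ionise before the alkyne inserts.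

**Step 12**
Reactants: 21 (2S)-2-[(3E)-5-[(tert-butyldimethylsilyl)oxy]-4-methylpent-3-en-1-yl]-2,8-dimethyl-2H-chromen-6-ol
Product: 22 tert-butyl{[(2E)-5-[(2S)-2,8-dimethyl-6-(triisopropylsilyloxy)-2H-chromen-2-yl]-2-methylpent-2-en-1-yl]oxy}dimethylsilane
Conditions: TIPSCl, imidazole, DMF, rt
Reagents that add atoms: triisopropylsilyl chloride, CC(C)[Si](Cl)(C(C)C)C(C)C
Why: silylation of the phenol removes the acidic O–H that would protonate the alkenylzirconium reagent, and the aryl triisopropylsilyl ether is chosen because it survives the acid of the next step.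

**Step 13**
Reactants: 22 tert-butyl{[(2E)-5-[(2S)-2,8-dimethyl-6-(triisopropylsilyloxy)-2H-chromen-2-yl]-2-methylpent-2-en-1-yl]oxy}dimethylsilane
Product: 23 (2E)-5-[(2S)-2,8-dimethyl-6-(triisopropylsilyloxy)-2H-chromen-2-yl]-2-methylpent-2-en-1-ol
Conditions: camphor-10-sulfonic acid (10 mol%), MeOH/CH2Cl2, 0 °C
Reagents that add atoms: none
Why: acid-catalysed methanolysis cleaves the primary alkyl silyl ether much faster than the hindered aryl silyl ether.

**Step 14**
Reactants: 23 (2E)-5-[(2S)-2,8-dimethyl-6-(triisopropylsilyloxy)-2H-chromen-2-yl]-2-methylpent-2-en-1-ol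
Product: 24 {[(2S)-2-[(3E)-5-bromo-4-methylpent-3-en-1-yl]-2,8-dimethyl-2H-chromen-6-yl]oxy}triisopropylsilane
Conditions: CBr4, PPh3, CH2Cl2, 0 °C
Reagents that add atoms: carbon tetrabromide, BrC(Br)(Br)Br
Why: the Appel bromination is an SN2 displacement at the primary allylic carbon under near-neutral conditions, so the E alkene and the chromene are kept.

**Step 15**
Reactants: 4 (S)-3,7-dimethyloct-6-en-1-yn-3-ol
Product: 25 triethyl{[(3S)-3,7-dimethyloct-6-en-1-yn-3-yl]oxy}silane
Conditions: TESOTf, 2,6-lutidine, CH2Cl2, −78 → 0 °C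
Reagents that add atoms: triethylsilyl trifluoromethanesulfonate, CC[Si](CC)(CC)OS(=O)(=O)C(F)(F)F
Why: silylation with the silyl triflate protects the hindered tertiary hydroxyl, which would otherwise consume Cp2Zr(H)Cl.

**Step 16**
Reactants: 25 triethyl{[(3S)-3,7-dimethyloct-6-en-1-yn-3-yl]oxy}silane; 24 {[(2S)-2-[(3E)-5-bromo-4-methylpent-3-en-1-yl]-2,8-dimethyl-2H-chromen-6-yl]oxy}triisopropylsilane
Product: 27 {[(2S)-2-[(3E,6E,8S)-4,8,12-trimethyl-8-(triethylsilyloxy)trideca-3,6,11-trien-1-yl]-2,8-dimethyl-2H-chromen-6-yl]oxy}triisopropylsilane, via alkenylzirconocene chloride 26 (not isolated)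
Conditions: 25 (1.4 equiv), Cp2Zr(H)Cl, THF, rt; then 24, Pd(PPh3)4 (5 mol%), THF, rt
Reagents that add atoms: none
Why: hydrozirconation adds H and Zr syn with zirconium on the terminal carbon to give the E-alkenylzirconocene, and the Negishi-type coupling catalysed by zerovalent palladium joins it to the primary terminus of the allyl unit with both alkene geometries retained, giving the E,E-1,4-diene without touching a stereocentre.

**Step 17**
Reactants: 27 {[(2S)-2-[(3E,6E,8S)-4,8,12-trimethyl-8-(triethylsilyloxy)trideca-3,6,11-trien-1-yl]-2,8-dimethyl-2H-chromen-6-yl]oxy}triisopropylsilane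
Product: 28 (2S)-2-[(3E,6E,8S)-8-hydroxy-4,8,12-trimethyltrideca-3,6,11-trien-1-yl]-2,8-dimethyl-2H-chromen-6-ol (CNP0155965.1)
Conditions: Bu4NF, AcOH, THF, 0 °C → rt, argon
Reagents that add atoms: none
Why: fluoride-mediated desilylation removes the aryl and the tertiary silyl ether together, and the acetic acid buffer keeps the electron-rich phenoxide from air oxidation.

**Compound list**
1 | geraniol | CC(C)=CCC/C(C)=C/CO | starting material
2 | (2S,3S)-2,3-epoxygeraniol | CC(C)=CCC[C@]1(C)O[C@H]1CO | intermediate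
3 | (2R,3S)-1-chloro-2,3-epoxy-3,7-dimethyloct-6-ene | CC(C)=CCC[C@]1(C)O[C@H]1CCl | intermediate
4 | (S)-3,7-dimethyloct-6-en-1-yn-3-ol | CC(C)=CCC[C@](C)(O)C#C | intermediate
5 | (2E,6S)-2,6-dimethyloct-2-en-7-yne-1,6-diol | OC/C(C)=C/CC[C@](C)(O)C#C | intermediate
6 | (3S,6E)-8-[(tert-butyldimethylsilyl)oxy]-3,7-dimethyloct-6-en-1-yn-3-ol | CC(C)(C)[Si](C)(C)OC/C(C)=C/CC[C@](C)(O)C#C | intermediate
7 | (3S,6E)-8-[(tert-butyldimethylsilyl)oxy]-1-iodo-3,7-dimethyloct-6-en-1-yn-3-ol | CC(C)(C)[Si](C)(C)OC/C(C)=C/CC[C@](C)(O)C#CI | intermediate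
8 | (1Z,3S,6E)-8-[(tert-butyldimethylsilyl)oxy]-1-iodo-3,7-dimethylocta-1,6-dien-3-ol | CC(C)(C)[Si](C)(C)OC/C(C)=C/CC[C@](C)(O)/C=C\I | intermediate
9 | trimethylsilylacetylene | C#C[Si](C)(C)C | starting material
10 | (3Z,5S,8E)-10-[(tert-butyldimethylsilyl)oxy]-5,9-dimethyl-1-(trimethylsilyl)deca-3,8-dien-1-yn-5-ol | CC(C)(C)[Si](C)(C)OC/C(C)=C/CC[C@](C)(O)/C=C\C#C[Si](C)(C)C | intermediate
11 | (3Z,5S,8E)-10-[(tert-butyldimethylsilyl)oxy]-5,9-dimethyldeca-3,8-dien-1-yn-5-ol | CC(C)(C)[Si](C)(C)OC/C(C)=C/CC[C@](C)(O)/C=C\C#C | intermediate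
12 | 2-bromopropene | C=C(C)Br | starting material
13 | chromium hexacarbonyl, Cr(CO)6 | O=C=[Cr](=C=O)(=C=O)(=C=O)(=C=O)=C=O | starting material
14 | isopropenyllithium | [Li]C(C)=C | intermediate
15 | lithium pentacarbonyl(2-methylprop-2-enoyl)chromate | [Li+].C=C(C)C([O-])=[Cr](=C=O)(=C=O)(=C=O)(=C=O)=C=O | intermediate
16 | tetramethylammonium pentacarbonyl(2-methylprop-2-enoyl)chromate | C[N+](C)(C)C.C=C(C)C([O-])=[Cr](=C=O)(=C=O)(=C=O)(=C=O)=C=O | intermediate
17 | pentacarbonyl[(2,2-dimethylpropanoyloxy)(prop-1-en-2-yl)methylidene]chromium | C=C(C)C(OC(=O)C(C)(C)C)=[Cr](=C=O)(=C=O)(=C=O)(=C=O)=C=O | intermediate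
18 | lithium (3Z,5S,8E)-10-[(tert-butyldimethylsilyl)oxy]-5,9-dimethyldeca-3,8-dien-1-yn-5-olate | CC(C)(C)[Si](C)(C)OC/C(C)=C/CC[C@](C)([O-])/C=C\C#C.[Li+] | intermediate
19 | pentacarbonyl[{[(3Z,5S,8E)-10-[(tert-butyldimethylsilyl)oxy]-5,9-dimethyldeca-3,8-dien-1-yn-5-yl]oxy}(prop-1-en-2-yl)methylidene]chromium | C=C(C)C(=[Cr](=C=O)(=C=O)(=C=O)(=C=O)=C=O)O[C@](C)(/C=C\C#C)CC/C=C(\C)CO[Si](C)(C)C(C)(C)C | intermediate
20 | tricarbonyl(η6-arene)chromium complex of 21 (ring A bound to chromium; written as two parts) | CC(C)(C)[Si](C)(C)OC/C(C)=C/CC[C@@]1(C)C=Cc2cc(O)cc(C)c2O1.O=C=[Cr](=C=O)=C=O | intermediate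
21 | (2S)-2-[(3E)-5-[(tert-butyldimethylsilyl)oxy]-4-methylpent-3-en-1-yl]-2,8-dimethyl-2H-chromen-6-ol | CC(C)(C)[Si](C)(C)OC/C(C)=C/CC[C@@]1(C)C=Cc2cc(O)cc(C)c2O1 | intermediate
22 | tert-butyl{[(2E)-5-[(2S)-2,8-dimethyl-6-(triisopropylsilyloxy)-2H-chromen-2-yl]-2-methylpent-2-en-1-yl]oxy}dimethylsilane | CC(C)(C)[Si](C)(C)OC/C(C)=C/CC[C@@]1(C)C=Cc2cc(O[Si](C(C)C)(C(C)C)C(C)C)cc(C)c2O1 | intermediate
23 | (2E)-5-[(2S)-2,8-dimethyl-6-(triisopropylsilyloxy)-2H-chromen-2-yl]-2-methylpent-2-en-1-ol | OC/C(C)=C/CC[C@@]1(C)C=Cc2cc(O[Si](C(C)C)(C(C)C)C(C)C)cc(C)c2O1 | intermediate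
24 | {[(2S)-2-[(3E)-5-bromo-4-methylpent-3-en-1-yl]-2,8-dimethyl-2H-chromen-6-yl]oxy}triisopropylsilane | BrC/C(C)=C/CC[C@@]1(C)C=Cc2cc(O[Si](C(C)C)(C(C)C)C(C)C)cc(C)c2O1 | intermediate
25 | triethyl{[(3S)-3,7-dimethyloct-6-en-1-yn-3-yl]oxy}silane | CC(C)=CCC[C@](C)(O[Si](CC)(CC)CC)C#C | intermediate
26 | chlorobis(cyclopentadienyl)[(1E,3S)-3,7-dimethyl-3-(triethylsilyloxy)octa-1,6-dien-1-yl]zirconium | CC(C)=CCC[C@](C)(O[Si](CC)(CC)CC)/C=C/[Zr](Cl)(C1C=CC=C1)C1C=CC=C1 | intermediate
27 | {[(2S)-2-[(3E,6E,8S)-4,8,12-trimethyl-8-(triethylsilyloxy)trideca-3,6,11-trien-1-yl]-2,8-dimethyl-2H-chromen-6-yl]oxy}triisopropylsilane | CC(C)=CCC[C@](C)(O[Si](CC)(CC)CC)/C=C/C/C(C)=C/CC[C@@]1(C)C=Cc2cc(O[Si](C(C)C)(C(C)C)C(C)C)cc(C)c2O1 | intermediate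
28 | (2S)-2-[(3E,6E,8S)-8-hydroxy-4,8,12-trimethyltrideca-3,6,11-trien-1-yl]-2,8-dimethyl-2H-chromen-6-ol | CC(C)=CCC[C@](C)(O)/C=C/C/C(C)=C/CC[C@@]1(C)C=Cc2cc(O)cc(C)c2O1 | target

**Step count**
Total: 17 steps. Longest linear sequence: 15 steps (steps 1–8, 10–14, 16, 17, from geraniol).

**Steps most likely to fail**

1. Step 11 (the benzannulation). The tertiary allylic C–O bond may ionise before the alkyne inserts, which would cost the alkoxy group or the configuration at C2. The rigid tether may fail to bring the alkyne onto chromium, so that intermolecular insertion and oligomerisation take over. The vinylketene may also be diverted to a cyclobutenone. The fallback uses known chemistry, sets out from 6 and returns at 22, and forms the O1–C8a bond by palladium catalysis. Commercial 4-amino-3-methylphenol is O-silylated (TIPSCl, imidazole) to 2-methyl-4-(triisopropylsilyloxy)aniline F1. Iodination ortho to nitrogen (N-iodosuccinimide, MeCN) gives 2-iodo-6-methyl-4-(triisopropylsilyloxy)aniline F2. Sandmeyer bromination (t-BuONO, CuBr2, MeCN) gives 2-bromo-1-iodo-3-methyl-5-(triisopropylsilyloxy)benzene F3. Sonogashira coupling of alkyne 6 at the C–I bond of F3 (Pd(PPh3)2Cl2, CuI, Et3N) gives (3S,6E)-1-[2-bromo-3-methyl-5-(triisopropylsilyloxy)phenyl]-8-[(tert-butyldimethylsilyl)oxy]-3,7-dimethyloct-6-en-1-yn-3-ol F4. Semihydrogenation over Pd/CaCO3 poisoned with Pb(OAc)2 and quinoline gives (1Z,3S,6E)-1-[2-bromo-3-methyl-5-(triisopropylsilyloxy)phenyl]-8-[(tert-butyldimethylsilyl)oxy]-3,7-dimethylocta-1,6-dien-3-ol F5. Intramolecular aryl etherification of the tertiary alcohol with the neighbouring C–Br bond (Pd(OAc)2, 2-(di-tert-butylphosphino)-1,1'-binaphthyl, Cs2CO3, toluene, 80 °C) closes the pyran without touching the carbinol C–O bond and gives 22.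

2. Step 10 (the alkoxycarbene). The hindered alkoxide may add more slowly than the acyloxycarbene decomposes, may add in conjugate fashion to the isopropenyl group, or may attack the acyl carbonyl. The fallback sets out from 16 and 11 and returns at 19, and replaces the transient acyloxycarbene by an isolable aryloxycarbene. Carbene 17 (from 16 and t-BuCOCl) is quenched with NaOPh to pentacarbonyl[phenoxy(prop-1-en-2-yl)methylidene]chromium F6, which is purified by chromatography. F6 is then treated with alkoxide 18 in THF from −40 to 0 °C, where exchange with loss of phenoxide can be given hours, to reach 19.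

3. Step 16 (the fragment union). Transmetalation from the hindered alkenylzirconocene may be slow, so that the allylpalladium intermediate homocouples, loses its E geometry or couples at its tertiary terminus; the alkenyl–zirconium bond may also be protonated. The fallback sets out from 24 and 4 and returns at 28, and forms the C5'–C6' bond at the alkyne stage. Copper-mediated alkynylation of bromide 24 with the free alkynol 4 (CuI, K2CO3, NaI, DMF) gives {[(2S)-2-[(3E,8S)-8-hydroxy-4,8,12-trimethyltrideca-3,11-dien-6-yn-1-yl]-2,8-dimethyl-2H-chromen-6-yl]oxy}triisopropylsilane F7. Hydroxyl-directed trans-hydroalumination with NaAlH2(OCH2CH2OMe)2 (THF, 0 °C) gives {[(2S)-2-[(3E,6E,8S)-8-hydroxy-4,8,12-trimethyltrideca-3,6,11-trien-1-yl]-2,8-dimethyl-2H-chromen-6-yl]oxy}triisopropylsilane F8. Bu4NF with AcOH then gives 28.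

**Further compounds**
F1 | step 11 | 2-methyl-4-(triisopropylsilyloxy)aniline | Cc1cc(O[Si](C(C)C)(C(C)C)C(C)C)ccc1N
F2 | step 11 | 2-iodo-6-methyl-4-(triisopropylsilyloxy)aniline | Cc1cc(O[Si](C(C)C)(C(C)C)C(C)C)cc(I)c1N
F3 | step 11 | 2-bromo-1-iodo-3-methyl-5-(triisopropylsilyloxy)benzene | Cc1cc(O[Si](C(C)C)(C(C)C)C(C)C)cc(I)c1Br
F4 | step 11 | (3S,6E)-1-[2-bromo-3-methyl-5-(triisopropylsilyloxy)phenyl]-8-[(tert-butyldimethylsilyl)oxy]-3,7-dimethyloct-6-en-1-yn-3-ol | CC(C)(C)[Si](C)(C)OC/C(C)=C/CC[C@](C)(O)C#Cc1cc(O[Si](C(C)C)(C(C)C)C(C)C)cc(C)c1Br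
F5 | step 11 | (1Z,3S,6E)-1-[2-bromo-3-methyl-5-(triisopropylsilyloxy)phenyl]-8-[(tert-butyldimethylsilyl)oxy]-3,7-dimethylocta-1,6-dien-3-ol | CC(C)(C)[Si](C)(C)OC/C(C)=C/CC[C@](C)(O)/C=C\c1cc(O[Si](C(C)C)(C(C)C)C(C)C)cc(C)c1Br
F6 | step 10 | pentacarbonyl[phenoxy(prop-1-en-2-yl)methylidene]chromium | C=C(C)C(Oc1ccccc1)=[Cr](=C=O)(=C=O)(=C=O)(=C=O)=C=O
F7 | step 16 | {[(2S)-2-[(3E,8S)-8-hydroxy-4,8,12-trimethyltrideca-3,11-dien-6-yn-1-yl]-2,8-dimethyl-2H-chromen-6-yl]oxy}triisopropylsilane | CC(C)=CCC[C@](C)(O)C#CC/C(C)=C/CC[C@@]1(C)C=Cc2cc(O[Si](C(C)C)(C(C)C)C(C)C)cc(C)c2O1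
F8 | step 16 | {[(2S)-2-[(3E,6E,8S)-8-hydroxy-4,8,12-trimethyltrideca-3,6,11-trien-1-yl]-2,8-dimethyl-2H-chromen-6-yl]oxy}triisopropylsilane | CC(C)=CCC[C@](C)(O)/C=C/C/C(C)=C/CC[C@@]1(C)C=Cc2cc(O[Si](C(C)C)(C(C)C)C(C)C)cc(C)c2O1
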